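Count the Ly groups in a closed flask: Ly + Ry + RyUj stays constant, and since Ry and Uj appear together and vanish together, their concentrations stay equal. Those two balances carry the reckoning.

    Ry + Uj → RyUj (k1 = 15 M⁻¹ s⁻¹)
    Ly + Wy ⇌ Ry + Uj (K2 = 1.7, k2 = 11000 M⁻¹ s⁻¹)

| setting | east | south-east | west | north-east |
|---|---|---|---|---|
| Ly | 0.0050 M | 0.0050 M | 0.0050 M | 0.0050 M (fed, over 2.40 s) |
| Wy | 5.00 mM (fed, over 2.40 s) | 5.00 mM | 5.00 mM | 5.00 mM |
| time | 3.0 s | 3.0 s |  | 3.0 s |
| remark | a stirred flask in which Wy is dosed at a steady rate over 2.40 s without added volume, worked up at 3.0 s | a closed flask charged with all of it at once and left for 3.0 s | one stirred flow tank at steady state, fed with the mixture as stated, mean residence time 3.0 s | a stirred flask in which Ly is dosed at a steady rate over 2.40 s without added volume, worked up at 3.0 s |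

- the set-up with the highest amount of Ry at the outlet or at the end, in percent of the Ly put in ("none" if the first two lie within 2 percentage points) (east / south-east / west / north-east / none)
- amount of Ry at the outlet or at the end, in percent of the Ly put in, east
- amount of Ry at the outlet or at the end, in percent of the Ly put in, south-east
- amount of Ry at the outlet or at the end, in percent of the Ly put in, west
- amount of Ry at the outlet or at the end, in percent of the Ly put in, north-east

Start with the vessel charged at once, south-east. The forward exchange has a half-life of 0.0126 s, far shorter than the run of 3.0 s, so you may hold the exchange at equilibrium. Ly and Wy stay equal here, so Ry over Ly is the square root of 1.7, and Ry is a share f = 56.6% of the Ly groups not yet in RyUj. Now define the drain time τ, the charge c = 0.0050 M divided by the starting rate of Ry + Uj → RyUj at equilibrium, which is one over k₁ f squared c: 41.6 s. The surviving fraction goes as one over one plus t/τ, so south-east ends at 52.8%.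

Change the vessel to the tank, west. There the loss equals t/τ times the surviving fraction squared, which gives 53.0%.

Change to dosing Wy, east. If Ry grows in step with the dose, the drain, which goes as Ry squared, counts a third of the dosing time, so the exposure is θ = 1.40 s. Put θ for t and you get 54.8%. Dosing Ly instead, north-east, gives the same figure, since Ly and Wy enter the scheme alike and their charges are equal. The top two tie.

The forecast says 54.4% east, 52.8% south-east, 52.8% west, 54.4% north-east, and none for the best, on the grounds that “Dosing either partner keeps Ry and Uj low for most of the run”. Your figures stand above it by 0.40 percentage points for the dosed pair and 0.20 points for the tank, with the same verdict.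

The simulation gives 54.4% east, 52.8% south-east, 52.8% west, 54.4% north-east, and none for the best. The half-life of Ly by the forward step alone, 0.013 s in south-east, stands against τ = 41.6 s, and the run of 3.0 s lies between them; south-east ends 3.8 points under f. Carry τ to north-east left for 30.0 s: θ becomes 28.4 s, the reckoning gives 33.6%, and the flask reads 33.5%.

The numbers of this flask were drawn at random within sensible limits; the flask was simulated.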